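**Plan**

- Retrosynthesis: the quinone is taken back to its hydroquinone, and the benzene ring (furan on C2) is cut at C4–C5. This unravels it through a dienylketene to a 3-furyl-4-hydroxy-4-vinylcyclobutenone.
- Enabling feature: the quinone ring has two para carbonyl carbons, three CH carbons and one carbon bonded to C2 of the furan. These map onto the C1 carbonyl, the C4 carbinol, the ring CH, the furyl-bearing C3 and the two vinyl carbons of that cyclobutenone.
- Further cuts: the ester C–O bond, the furan C2–cyclobutene bond (furyllithium plus an alkoxycyclobutenone), the vinyl–carbinol bond (vinyl Grignard plus the semisquarate from diisopropyl squarate), and the side-chain CH(OH)–CH2 bond and trisubstituted alkene (allylation, cross-metathesis).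
- Forward order: the side chain is built on the bromofuran (steps 1–4) and the four-membered ring is prepared from the squarate (steps 5–7). The two are joined (step 8), acylated and unmasked (steps 9–10), the six-membered ring is formed (step 11) and oxidised (step 12).
- Stereochemistry: the single stereocentre comes from an (S)-BINOL/Ti(OiPr)4-catalysed allylation on the Si face of the furaldehyde and is not touched afterwards.

Key step: step 11

Assumption: the ring carbinol carbon created by the vinyl Grignard addition is carried as both configurations, so every later four-membered-ring compound is a pair of epimers at that carbon until the ring expansion erases it.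

**Route**

Step 1
Reactants: 1 5-bromofuran-3-carboxylic acid
Product: 2 (5-bromofuran-3-yl)methanol
Conditions: BH3·THF, THF, 0 °C → rt; then H2O
Reagents that add atoms: none
Why: Chemoselective borane reduction of a carboxylic acid proceeds through the acyloxyborane and should leave the furyl bromide and the furan ring untouched.

Step 2
Reactants: 2 (5-bromofuran-3-yl)methanol
Product: 3 5-bromofuran-3-carbaldehyde
Conditions: Dess–Martin periodinane, CH2Cl2, 0 °C → rt
Reagents that add atoms: none
Why: Dess–Martin oxidation should convert the activated primary alcohol into the aldehyde under neutral conditions without over-oxidation or damage to the bromofuran.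

Step 3
Reactants: 3 5-bromofuran-3-carbaldehyde; 4 allyltributylstannane
Product: 5 (S)-1-(5-bromofuran-3-yl)but-3-en-1-ol
Conditions: (S)-BINOL (10 mol %), Ti(OiPr)4 (10 mol %), 4 Å molecular sieves, CH2Cl2; then 3 and CH2=CHCH2SnBu3, −20 °C; aqueous NaHCO3 work-up
Reagents that add atoms: allyltributylstannane (4), C=CC[Sn](CCCC)(CCCC)CCCC
Why: In this Keck asymmetric allylation the chiral Lewis acid from (S)-BINOL and Ti(OiPr)4 should bind the aldehyde and expose its Si face to the allylstannane, which sets the (S) carbinol centre.

Step 4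
Reactants: 5 (S)-1-(5-bromofuran-3-yl)but-3-en-1-ol; 6 2-methylbut-2-ene
Product: 7 (S)-1-(5-bromofuran-3-yl)-4-methylpent-3-en-1-ol
Conditions: second-generation Grubbs catalyst (H2IMes)(PCy3)Cl2Ru=CHPh (5 mol %), 2-methylbut-2-ene (excess), CH2Cl2, 35 °C, sealed vessel
Reagents that add atoms: 2-methylbut-2-ene (6), CC=C(C)C
Why: Olefin cross-metathesis of a terminal alkene with excess 2-methylbut-2-ene is a standard way to turn an allyl group into a prenyl group; it tolerates the free alcohol, releases propene and does not involve the stereocentre.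

Step 5
Reactants: 8 diisopropyl squarate
Product: 10 3-(propan-2-yloxy)cyclobut-3-ene-1,2-dione, via hydride adduct 9 (not isolated)
Conditions: LiAlH(OtBu)3, THF, −78 °C; then 6 M HCl, 0 °C → rt
Reagents that add atoms: water, O
Why: 1,2-Reduction of one squarate carbonyl by the bulky hydride, then acid-promoted loss of the new hydroxyl, capture of the alkoxy-stabilised allyl cation by water and loss of isopropanol (hydrolytic allylic transposition of a squarate adduct) should put a hydrogen on the ring alkene.

Step 6
Reactants: 10 3-(propan-2-yloxy)cyclobut-3-ene-1,2-dione; 11 vinylmagnesium bromide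
Product: 12 4-ethenyl-4-hydroxy-3-(propan-2-yloxy)cyclobut-2-en-1-one (racemic)
Conditions: CH2=CHMgBr, THF, −78 °C; saturated aqueous NH4Cl
Reagents that add atoms: vinylmagnesium bromide (11), C=C[Mg]Br
Why: Grignard 1,2-addition should go to the ketone next to the alkoxy-bearing carbon because the other carbonyl is deactivated as a vinylogous ester, the usual regiochemistry for 3-alkoxycyclobutenediones.

Step 7
Reactants: 12 4-ethenyl-4-hydroxy-3-(propan-2-yloxy)cyclobut-2-en-1-one
Product: 13 4-ethenyl-3-(propan-2-yloxy)-4-(triethylsilyloxy)cyclobut-2-en-1-one (racemic)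
Conditions: Et3SiOTf, 2,6-lutidine, CH2Cl2, −78 → 0 °C
Reagents that add atoms: triethylsilyl trifluoromethanesulfonate, CC[Si](CC)(CC)OS(=O)(=O)C(F)(F)F
Why: Silylation of the tertiary alcohol with a silyl triflate and a hindered base removes the acidic proton before an organolithium is used and prevents alkoxide-driven opening of the four-membered ring.

Step 8
Reactants: 7 (S)-1-(5-bromofuran-3-yl)-4-methylpent-3-en-1-ol; 13 4-ethenyl-3-(propan-2-yloxy)-4-(triethylsilyloxy)cyclobut-2-en-1-one
Product: 16 4-ethenyl-3-{4-[(1S)-1-hydroxy-4-methylpent-3-en-1-yl]furan-2-yl}-4-(triethylsilyloxy)cyclobut-2-en-1-one, via dilithiated furan 14 (not isolated), via carbinol adduct 15 (not isolated)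
Conditions: 7, n-BuLi (2.05 equiv), THF, −78 °C; then 13, −78 °C; then 1 M HCl, −78 → 0 °C
Reagents that add atoms: water, O
Why: n-BuLi should first deprotonate the alcohol and then exchange bromine for lithium at C5 of the furan; the furyllithium adds 1,2 to the vinylogous ester carbonyl of 13, and dilute acid then ionises the furyl carbinol, water captures the isopropoxy-stabilised cation and isopropanol is lost (Stork–Danheiser-type 1,3-carbonyl transposition), placing the furan on the ring alkene next to the quaternary carbinol carbon.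

Step 9
Reactants: 16 4-ethenyl-3-{4-[(1S)-1-hydroxy-4-methylpent-3-en-1-yl]furan-2-yl}-4-(triethylsilyloxy)cyclobut-2-en-1-one; 17 3-methylbut-2-enoic acid
Product: 18 (1S)-1-{5-[4-ethenyl-3-oxo-4-(triethylsilyloxy)cyclobut-1-en-1-yl]furan-3-yl}-4-methylpent-3-en-1-yl 3-methylbut-2-enoate
Conditions: 17, DCC, 4-(dimethylamino)pyridine (0.1 equiv), CH2Cl2, 0 °C → rt
Reagents that add atoms: 3-methylbut-2-enoic acid (17), CC(C)=CC(=O)O
Why: Steglich esterification should acylate the only free hydroxyl with retention at the stereocentre, and activating the free acid with a carbodiimide avoids the acid chloride/amine conditions under which this acyl group deconjugates through a vinylketene.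

Step 10
Reactants: 18 (1S)-1-{5-[4-ethenyl-3-oxo-4-(triethylsilyloxy)cyclobut-1-en-1-yl]furan-3-yl}-4-methylpent-3-en-1-yl 3-methylbut-2-enoate
Product: 19 (1S)-1-[5-(4-ethenyl-4-hydroxy-3-oxocyclobut-1-en-1-yl)furan-3-yl]-4-methylpent-3-en-1-yl 3-methylbut-2-enoate
Conditions: HF·pyridine, pyridine, THF, 0 °C → rt
Reagents that add atoms: none
Why: Fluoride-mediated desilylation with buffered HF·pyridine should cleave the tertiary triethylsilyl ether without affecting the ester, the furan or the enone.

Step 11
Reactants: 19 (1S)-1-[5-(4-ethenyl-4-hydroxy-3-oxocyclobut-1-en-1-yl)furan-3-yl]-4-methylpent-3-en-1-yl 3-methylbut-2-enoate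
Product: 22 (1S)-1-[5-(2,5-dihydroxyphenyl)furan-3-yl]-4-methylpent-3-en-1-yl 3-methylbut-2-enoate, via dienylketene 20 (not isolated), via cyclohexadienone 21 (not isolated)
Conditions: toluene (degassed, 0.01 M), 110 °C, argon
Reagents that add atoms: none
Why: Heating should open the cyclobutenone by conrotatory 4π cleavage of the C1–C4 bond to dienylketene 20, the C4 hydroxyl turning outward as donor groups do, which leaves the vinyl group cis to the ketene. The ketene C=C, the ring-derived C=C and the vinyl group then form a hexatriene that closes by thermally allowed disrotatory 6π electrocyclisation, the ketene carbon bonding to the vinyl CH2 terminus to make the six-membered carbocycle 21, which enolises to the aromatic hydroquinone 22. The closest known reaction type is the thermal ring expansion of 4-alkenyl-4-hydroxycyclobutenones to hydroquinones (Moore rearrangement). No stereocentre is created; the ring carbinol centre, present as both configurations, is erased and the remote (S) ester centre is not involved. The selectivity required is torquoselectivity (vinyl inward, hydroxyl outward), which the oxygen donor on C4 secures and which also keeps the hydroxyl away from the ketene so that lactonisation is avoided. The furan on C3 cannot compete as a 6π partner because it is cross-conjugated to the ketene, so only the vinyl group can close the ring.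

Step 12
Reactants: 22 (1S)-1-[5-(2,5-dihydroxyphenyl)furan-3-yl]-4-methylpent-3-en-1-yl 3-methylbut-2-enoate
Product: 23 (1S)-1-[5-(3,6-dioxocyclohexa-1,4-dien-1-yl)furan-3-yl]-4-methylpent-3-en-1-yl 3-methylbut-2-enoate (CNP0314322.1)
Conditions: Ag2O, MgSO4, Et2O, rt (crude 22 used at once)
Reagents that add atoms: none
Why: Ag2O is a mild two-electron oxidant for the hydroquinone-to-quinone oxidation and should leave the furan, the allylic ester and the trisubstituted alkenes intact.

**Compound list**

1 | 5-bromofuran-3-carboxylic acid | O=C(O)c1coc(Br)c1 | starting material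
2 | (5-bromofuran-3-yl)methanol | OCc1coc(Br)c1 | intermediate
3 | 5-bromofuran-3-carbaldehyde | O=Cc1coc(Br)c1 | intermediate
4 | allyltributylstannane | C=CC[Sn](CCCC)(CCCC)CCCC | starting material
5 | (S)-1-(5-bromofuran-3-yl)but-3-en-1-ol | C=CC[C@H](O)c1coc(Br)c1 | intermediate
6 | 2-methylbut-2-ene | CC=C(C)C | starting material
7 | (S)-1-(5-bromofuran-3-yl)-4-methylpent-3-en-1-ol | CC(C)=CC[C@H](O)c1coc(Br)c1 | intermediate
8 | diisopropyl squarate | CC(C)OC1=C(OC(C)C)C(=O)C1=O | starting material
9 | 4-hydroxy-2,3-di(propan-2-yloxy)cyclobut-2-en-1-one (racemic, not isolated) | CC(C)OC1=C(OC(C)C)C(=O)C1O | intermediate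
10 | 3-(propan-2-yloxy)cyclobut-3-ene-1,2-dione | CC(C)OC1=CC(=O)C1=O | intermediate
11 | vinylmagnesium bromide | C=C[Mg]Br | starting material
12 | 4-ethenyl-4-hydroxy-3-(propan-2-yloxy)cyclobut-2-en-1-one (racemic) | CC(C)OC1=CC(=O)C1(O)C=C | intermediate
13 | 4-ethenyl-3-(propan-2-yloxy)-4-(triethylsilyloxy)cyclobut-2-en-1-one (racemic) | CC(C)OC1=CC(=O)C1(O[Si](CC)(CC)CC)C=C | intermediate
14 | lithium (S)-1-(5-lithiofuran-3-yl)-4-methylpent-3-en-1-olate (not isolated) | CC(C)=CC[C@H](O[Li])c1coc([Li])c1 | intermediate
15 | 2-ethenyl-4-{4-[(1S)-1-hydroxy-4-methylpent-3-en-1-yl]furan-2-yl}-1-(propan-2-yloxy)-3-(triethylsilyloxy)cyclobut-1-en-4-ol, written in SMILES order as the furyl carbinol adduct (both ring configurations, not isolated) | CC(C)=CC[C@H](O)c1coc(C2(O)C=C(OC(C)C)C2(O[Si](CC)(CC)CC)C=C)c1 | intermediate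
16 | 4-ethenyl-3-{4-[(1S)-1-hydroxy-4-methylpent-3-en-1-yl]furan-2-yl}-4-(triethylsilyloxy)cyclobut-2-en-1-one (both configurations at ring C4) | CC(C)=CC[C@H](O)c1coc(C2=CC(=O)C2(O[Si](CC)(CC)CC)C=C)c1 | intermediate
17 | 3-methylbut-2-enoic acid | CC(C)=CC(=O)O | starting material
18 | (1S)-1-{5-[4-ethenyl-3-oxo-4-(triethylsilyloxy)cyclobut-1-en-1-yl]furan-3-yl}-4-methylpent-3-en-1-yl 3-methylbut-2-enoate (both configurations at ring C4) | CC(C)=CC[C@H](OC(=O)C=C(C)C)c1coc(C2=CC(=O)C2(O[Si](CC)(CC)CC)C=C)c1 | intermediate
19 | (1S)-1-[5-(4-ethenyl-4-hydroxy-3-oxocyclobut-1-en-1-yl)furan-3-yl]-4-methylpent-3-en-1-yl 3-methylbut-2-enoate (both configurations at ring C4) | CC(C)=CC[C@H](OC(=O)C=C(C)C)c1coc(C2=CC(=O)C2(O)C=C)c1 | intermediate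
20 | (Z)-dienylketene: (1S)-1-{5-[(3Z)-4-hydroxy-1-oxohexa-1,3,5-trien-3-yl]furan-3-yl}-4-methylpent-3-en-1-yl 3-methylbut-2-enoate (not isolated) | CC(C)=CC[C@H](OC(=O)C=C(C)C)c1coc(/C(C=C=O)=C(/C=C)O)c1 | intermediate
21 | (1S)-1-[5-(6-hydroxy-3-oxocyclohexa-1,5-dien-1-yl)furan-3-yl]-4-methylpent-3-en-1-yl 3-methylbut-2-enoate (not isolated) | CC(C)=CC[C@H](OC(=O)C=C(C)C)c1coc(C2=CC(=O)CC=C2O)c1 | intermediate
22 | (1S)-1-[5-(2,5-dihydroxyphenyl)furan-3-yl]-4-methylpent-3-en-1-yl 3-methylbut-2-enoate | CC(C)=CC[C@H](OC(=O)C=C(C)C)c1coc(-c2cc(O)ccc2O)c1 | intermediate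
23 | (1S)-1-[5-(3,6-dioxocyclohexa-1,4-dien-1-yl)furan-3-yl]-4-methylpent-3-en-1-yl 3-methylbut-2-enoate | CC(C)=CC[C@H](OC(=O)C=C(C)C)c1coc(C2=CC(=O)C=CC2=O)c1 | target

**Step count and risks**

Total steps: 12. Longest linear sequence: 9 steps (steps 1–4 and 8–12); steps 5–7 form the second branch.

Steps most likely to fail:

1. Step 8 (dianion addition and hydrolytic transposition). What may go wrong: protonation of the furyllithium by hydroxyl that is not yet deprotonated, or electrocyclic opening or silyl migration in the cyclobutene alkoxide before it is protonated, so that the transposed enone does not form. The fallback reverses the order of the two carbonyl additions and sets out from 7 and 10. Alcohol 7 would be silylated (Et3SiCl, imidazole) to (S)-[1-(5-bromofuran-3-yl)-4-methylpent-3-enyloxy]triethylsilane F1. Dione 10 would be converted with 1,2-bis(trimethylsilyloxy)ethane and Me3SiOTf into its monoketal at the more electrophilic carbonyl, 3-isopropoxy-5,8-dioxaspiro[3.4]oct-2-en-1-one F2. Bromine–lithium exchange on F1 (n-BuLi, THF, −78 °C), addition to the remaining carbonyl of F2 and treatment with aqueous HCl should effect transposition, ketal hydrolysis and loss of the side-chain silyl group, giving (S)-3-[4-(1-hydroxy-4-methylpent-3-enyl)furan-2-yl]cyclobut-3-ene-1,2-dione F3. Steglich esterification with 17 would give (S)-1-[5-(3,4-dioxocyclobut-1-enyl)furan-3-yl]-4-methylpent-3-enyl 3-methylbut-2-enoate F4. Vinylmagnesium bromide 11 at −78 °C should then add to the ketone next to the furyl-bearing carbon, the other carbonyl being deactivated through the furan, and the route is rejoined at 19. Any regioisomeric adduct, (S)-1-[5-(3-ethenyl-3-hydroxy-4-oxocyclobut-1-enyl)furan-3-yl]-4-methylpent-3-enyl 3-methylbut-2-enoate F5, would give the same hydroquinone 22 in step 11.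

2. Step 11 (ring expansion). What may go wrong: inward rotation of the hydroxyl followed by lactonisation of the ketene to a butenolide, ketene oligomerisation, or oxidative decomposition of the unprotected hydroquinone at 110 °C. The fallback runs the ring expansion on the silyl ether, which cannot lactonise and delivers a protected hydroquinone; it also avoids removing the hindered tertiary silyl ether at the four-membered-ring stage. It sets out from 18: thermolysis in degassed toluene at 110 °C should give (S)-1-{5-[5-hydroxy-2-(triethylsilyloxy)phenyl]furan-3-yl}-4-methylpent-3-en-1-yl 3-methylbut-2-enoate F6. Its aryl silyl ether would be cleaved with HF·pyridine, and the route is rejoined at 22.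

3. Step 3 (asymmetric allylation). What may go wrong: poor facial selectivity or slow turnover of the (S)-BINOL/Ti(OiPr)4 catalyst with the heteroaromatic aldehyde. The fallback sets the stereocentre by enzymatic kinetic resolution instead of asymmetric C–C bond formation and sets out from 3. Zinc-mediated Barbier allylation with allyl bromide (Zn, aqueous NH4Cl/THF) would give racemic 1-(5-bromofuran-3-yl)but-3-en-1-ol F7. Burkholderia cepacia lipase with vinyl acetate should acetylate the (R) enantiomer to (R)-1-(5-bromofuran-3-yl)but-3-en-1-yl acetate F8 and leave the (S) alcohol, which is separated and rejoins the route at 5.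

Further compounds
F1 | step 8 | (S)-[1-(5-bromofuran-3-yl)-4-methylpent-3-enyloxy]triethylsilane | CC(C)=CC[C@H](O[Si](CC)(CC)CC)c1coc(Br)c1
F2 | step 8 | 3-isopropoxy-5,8-dioxaspiro[3.4]oct-2-en-1-one | CC(C)OC1=CC(=O)C12OCCO2
F3 | step 8 | (S)-3-[4-(1-hydroxy-4-methylpent-3-enyl)furan-2-yl]cyclobut-3-ene-1,2-dione | CC(C)=CC[C@H](O)c1coc(C2=CC(=O)C2=O)c1
F4 | step 8 | (S)-1-[5-(3,4-dioxocyclobut-1-enyl)furan-3-yl]-4-methylpent-3-enyl 3-methylbut-2-enoate | CC(C)=CC[C@H](OC(=O)C=C(C)C)c1coc(C2=CC(=O)C2=O)c1
F5 | step 8 | (S)-1-[5-(3-ethenyl-3-hydroxy-4-oxocyclobut-1-enyl)furan-3-yl]-4-methylpent-3-enyl 3-methylbut-2-enoate | CC(C)=CC[C@H](OC(=O)C=C(C)C)c1coc(C2=CC(O)(C=C)C2=O)c1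
F6 | step 11 | (S)-1-{5-[5-hydroxy-2-(triethylsilyloxy)phenyl]furan-3-yl}-4-methylpent-3-en-1-yl 3-methylbut-2-enoate | CC(C)=CC[C@H](OC(=O)C=C(C)C)c1coc(-c2cc(O)ccc2O[Si](CC)(CC)CC)c1
F7 | step 3 | racemic 1-(5-bromofuran-3-yl)but-3-en-1-ol | C=CCC(O)c1coc(Br)c1
F8 | step 3 | (R)-1-(5-bromofuran-3-yl)but-3-en-1-yl acetate | C=CC[C@@H](OC(C)=O)c1coc(Br)c1
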